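**Plan**

1. Retrosynthesis: in each 2,2-dimethyl-2H-pyran ring the aryl C7–O bond, the C8–C4′ bond and the O–CMe2 bond are cut together (aryne + 3-methylbut-2-enal). This leads back to the bis(8-SiMe3/7-OTf) cyclobutane core. The cyclobutane bonds C3–C4′ and C4–C3′ are then cut to a coumarin monomer.
2. Forward: umbelliferone → 8-iodide → one-pot retro-Brook/triflation gives monomer 6. A Lewis-acid-mediated syn head-to-tail [2+2] photodimerisation closes the cyclobutane (7). One fluoride operation then generates both 7,8-arynes and closes both pyran rings (16).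
3. Enabling feature: the pyran oxygen on C7 and the pyran carbon C4′ on C8 are neighbouring substituents of the coumarin benzo ring, which is the footprint of a C7≡C8 aryne. The lactone oxygen O1 on C8a, beside that triple bond, steers O to C7 and C to C8. A 2,2-dimethyl-2H-chromene is the oxa-6π isomer of the o-quinone methide that an aryne makes from an enal.
4. Benefit: the photochromic chromene C=C bonds are absent during the photochemical step, and the C2 axis lets both rings (six bonds) form in one operation.
5. Stereochemistry: all four centres (3S,4R,3′S,4′R, coumarin numbering, all-cis H) are set in step 3. Cis fusion comes from the suprafacial [2+2], syn head-to-tail from the Lewis-acid exciplex, and absolute sense from the chiral oxazaborolidine. The chirality lies only in which phenol lactonises which carboxyl (opening both lactones gives an achiral all-cis diacid), so step 4 is run dry and non-hydrolytic.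

Key step: step 4

Assumption: the sense of induction of the chiral Lewis acid in step 3 cannot be derived with certainty from its intramolecular precedent, so the catalyst antipode (both are available from (S)- or (R)-proline) is fixed in a pilot run with configurational assignment; the descriptors are derived from the target SMILES.

**Step 1**
Reactants: 1 umbelliferone (7-hydroxy-2H-chromen-2-one)
Product: 2 7-hydroxy-8-iodo-2H-chromen-2-one
Conditions: I2, KI, aq. NH3 (20%), 0 °C → rt; then dilute H2SO4 to pH 3
Reagents that add atoms: iodine II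
Why: Electrophilic aromatic iodination of the 7-phenolate should occur at C8, the position between O7 and the O1-bearing C8a that is favoured by the C7=C8 bond fixation of the coumarin.

**Step 2**
Reactants: 2 7-hydroxy-8-iodo-2H-chromen-2-one
Product: 6 2-oxo-8-(trimethylsilyl)-2H-chromen-7-yl trifluoromethanesulfonate, via silyl ether 3 (not isolated), via aryllithium 4 (not isolated), via lithium phenolate 5 (not isolated)
Conditions: HMDS, THF, 65 °C, then volatiles off; n-BuLi, THF, −100 → −78 °C; Tf2O, −78 → 0 °C
Reagents that add atoms: hexamethyldisilazane C[Si](C)(C)N[Si](C)(C)C; trifluoromethanesulfonic anhydride O=S(=O)(OS(=O)(=O)C(F)(F)F)C(F)(F)F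
Why: After O-silylation, iodine–lithium exchange at −100 °C should outpace addition to the lactone and trigger the 1,3 O→C silyl shift (retro-Brook rearrangement) to the 8-silyl phenolate, which is triflated in the same pot, the standard entry to o-silylaryl triflates.

**Step 3**
Reactants: 6 2-oxo-8-(trimethylsilyl)-2H-chromen-7-yl trifluoromethanesulfonate (2 equiv)
Product: 7 (3S,4R,3′S,4′R)-syn head-to-tail cyclobutane dimer of 6 (units joined C3–C4′ and C4–C3′; all four cyclobutane H cis; each arene 8-SiMe3 and 7-OTf)
Conditions: AlBr3-activated B-aryl oxazaborolidine from an α,α-diarylprolinol (0.5 equiv), CH2Cl2, −75 °C, hν (366 nm)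
Reagents that add atoms: none
Why: Proposed new method: the Lewis acid binds the lactone carbonyl and red-shifts the absorption so that only the complex is excited at 366 nm; with 0.5 equiv of acid half of 6 stays free and π-stacks in the singlet exciplex with the electrophilic C4 of the complex over its nucleophilic C3, which should give the cis-fused, syn, head-to-tail cyclobutane as in BF3-promoted coumarin photodimerisation, while the diarylprolinol-derived oxazaborolidine shields one face of the bound coumarin so that the partner adds to the open face and thereby fixes C3/C4 and, through the C2-symmetric syn head-to-tail topology, C3′/C4′; the closest known reaction type is the enantioselective intramolecular [2+2] photocycloaddition of coumarins under the same chiral Lewis acid.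

**Step 4**
Reactants: 7 (3S,4R,3′S,4′R)-syn head-to-tail bis(silyl triflate) dimer; 8 3-methylbut-2-enal (excess)
Product: 16 CNP0167575.1 = (3S,4R,3′S,4′R)-syn head-to-tail cyclobutane dimer of seselin, via aryne 9 (not isolated), via benzoxete 10 (not isolated), via o-quinone methide 11 (not isolated), via mono-chromene 12 (not isolated), via second aryne 13 (not isolated), via second benzoxete 14 (not isolated), via second o-quinone methide 15 (not isolated)
Conditions: CsF (6 equiv), 3-methylbut-2-enal (10 equiv), 4 Å MS, MeCN–toluene (1:1), 50 °C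
Reagents that add atoms: none
Why: Fluoride removes SiMe3 from C8 and triflate leaves from C7 (a far better leaving group than the lactone carboxylate on C8a) to give the 7,8-aryne 9; the carbonyl oxygen of 8 adds to C7, forming the aryl C7–O bond, and the C8 carbanion closes on the carbonyl carbon to benzoxete 10, which opens by 4π-electrocyclic O–CH cleavage to the o-quinone methide 11. Thermal disrotatory oxa-6π-electrocyclisation of the (Z)-1-oxatriene O=C7–C8=CH–CH=CMe2 forms the O–CMe2 bond, rearomatises the arene and closes the 2H-pyran ring (12), and the same sequence on the second, C2-related arene (13–15) gives 16. The closest known reaction type is the annulation of arynes from o-silylaryl triflates with α,β-unsaturated aldehydes to 2H-chromenes. Ring closures: the transient oxete by stepwise formal [2+2] addition across C=O, the pyran by 6π-electrocyclisation. No new stereocentre remains (the oxete carbon becomes sp2), and the four cyclobutane centres are spectators because dry fluoride in MeCN should neither open nor epimerise the cis-fused lactones. The selectivity required is regiochemical (O at C7, C at C8): the inductively withdrawing lactone oxygen O1 on C8a, beside the triple bond, distorts the aryne so that C7 is the flatter, more electrophilic terminus and negative charge builds at C8 next to O1, while the β,β-dimethyl groups of the enal disfavour the [4+2] mode and excess enal outruns capture of 11 by a second aryne.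

**Compound list**

1 | umbelliferone (7-hydroxy-2H-chromen-2-one) | O=c1ccc2ccc(O)cc2o1 | starting material
2 | 7-hydroxy-8-iodo-2H-chromen-2-one | O=c1ccc2ccc(O)c(I)c2o1 | intermediate
3 | 8-iodo-7-(trimethylsilyloxy)-2H-chromen-2-one | C[Si](C)(C)Oc1ccc2ccc(=O)oc2c1I | intermediate
4 | 8-lithio-7-(trimethylsilyloxy)-2H-chromen-2-one | [Li]c1c(O[Si](C)(C)C)ccc2ccc(=O)oc12 | intermediate
5 | lithium 2-oxo-8-(trimethylsilyl)-2H-chromen-7-olate | [Li+].[O-]c1ccc2ccc(=O)oc2c1[Si](C)(C)C | intermediate
6 | 2-oxo-8-(trimethylsilyl)-2H-chromen-7-yl trifluoromethanesulfonate | C[Si](C)(C)c1c(OS(=O)(=O)C(F)(F)F)ccc2ccc(=O)oc12 | intermediate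
7 | (3S,4R,3′S,4′R)-syn head-to-tail cyclobutane dimer of 6; all-cis cyclobutane H; bis(8-SiMe3, 7-OTf) | C[Si](C)(C)c2c(ccc3c2OC(=O)[C@H]2[C@@H]3[C@H]3C(=O)Oc4c([Si](C)(C)C)c(ccc4[C@H]32)OS(=O)(=O)C(F)(F)F)OS(=O)(=O)C(F)(F)F | intermediate
8 | 3-methylbut-2-enal | CC(C)=CC=O | starting material
9 | 7,8-aryne on one dihydrocoumarin unit of 7; other unit unchanged; cyclobutane centres as in 7 | C2#CC=CC3=C2OC(=O)[C@H]2[C@@H]3[C@H]3C(=O)Oc4c([Si](C)(C)C)c(ccc4[C@H]32)OS(=O)(=O)C(F)(F)F | intermediate
10 | benzoxete from 9 and 8 (O on C7, CH(CH=CMe2) on C8; either configuration at the oxete carbon) | CC(C)=CC5c2c(ccc3c2OC(=O)[C@H]2[C@@H]3[C@H]3C(=O)Oc4c([Si](C)(C)C)c(ccc4[C@H]32)OS(=O)(=O)C(F)(F)F)O5 | intermediate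
11 | (Z)-o-quinone methide (C7=O, C8=CH–CH=CMe2) on the first unit | CC(C)=C/C=C2\C(=O)C=CC3=C2OC(=O)[C@H]2[C@@H]3[C@H]3C(=O)Oc4c([Si](C)(C)C)c(ccc4[C@H]32)OS(=O)(=O)C(F)(F)F | intermediate
12 | mono-chromene: first 2,2-dimethyl-2H-pyran ring closed; second arene still 8-SiMe3/7-OTf | CC1(C)C=Cc2c(ccc3c2OC(=O)[C@H]2[C@@H]3[C@H]3C(=O)Oc4c([Si](C)(C)C)c(ccc4[C@H]32)OS(=O)(=O)C(F)(F)F)O1 | intermediate
13 | 7,8-aryne on the second unit of 12 | CC1(C)C=Cc2c(ccc3c2OC(=O)[C@H]2[C@@H]3[C@H]3C(=O)OC4=C(C=CC#C4)[C@H]32)O1 | intermediate
14 | benzoxete on the second unit (either configuration at the oxete carbon) | CC1(C)C=Cc2c(ccc3c2OC(=O)[C@H]2[C@@H]3[C@H]3C(=O)Oc4c5c(ccc4[C@H]32)OC5C=C(C)C)O1 | intermediate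
15 | (Z)-o-quinone methide on the second unit | CC1(C)C=Cc2c(ccc3c2OC(=O)[C@H]2[C@@H]3[C@H]3C(=O)OC4=C(C=CC(=O)/C4=C\C=C(C)C)[C@H]32)O1 | intermediate
16 | CNP0167575.1, (3S,4R,3′S,4′R)-syn head-to-tail cyclobutane dimer of seselin (all-cis cyclobutane H) | CC1(C)C=Cc2c(ccc3c2OC(=O)[C@H]2[C@@H]3[C@H]3C(=O)Oc4c5c(ccc4[C@H]32)OC(C)(C)C=C5)O1 | target

**Step count and risks**

Total step count: 4. Longest linear sequence: 4 steps (1 → 2 → 6 → 7 → 16).

Steps most likely to fail:

1. Step 3 (Proposed new method). Facial discrimination by the catalyst may be poor, uncomplexed 6 may dimerise in a racemic background reaction, head-to-head or anti dimerisation may compete, or the strong Lewis acid may cause protodesilylation. Fallback, setting out from 6 and coming back at 7: 6 is irradiated (≥350 nm, CH2Cl2, 0 °C) with BF3·OEt2 (0.5 equiv), the known achiral way to syn head-to-tail coumarin photodimers. This should give 7 as a racemate with its mirror image, the (3R,4S,3′R,4′S)-dimer F1. The antipodes are separated by preparative chromatography on a polysaccharide chiral stationary phase, and F1 is returned to 6 by cycloreversion at 254 nm.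

2. Step 4. Fluoride or adventitious hydroxide may open the aryl-ester lactones, which would also start C→O silyl migration and erode enantiopurity by lactone exchange. The o-quinone methide may be captured by a second aryne, or the second annulation may stall. Fallback, setting out from 1 and coming back at 16: 1 is O-alkylated with 3-chloro-3-methylbut-1-yne (K2CO3, KI, cat. CuCl, acetone, 60 °C) to 7-[(2-methylbut-3-yn-2-yl)oxy]-2H-chromen-2-one F2. F2 is rearranged in N,N-diethylaniline at 200 °C (aryl propargyl ether Claisen rearrangement, 1,5-H shift, oxa-6π closure) to seselin F3. F3 is photodimerised under Lewis-acid complexation as in step 3; if induction fails, BF3·OEt2 is used and 16 is separated from its mirror image, the (3R,4S,3′R,4′S)-dimer F4, on a chiral stationary phase.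

3. Step 2. Butyllithium or the aryllithium may add to the coumarin lactone before exchange and silyl migration are complete. Fallback, setting out from 2 and coming back at 6: 2 is acetylated (Ac2O, pyridine) to 8-iodo-2-oxo-2H-chromen-7-yl acetate F5. Pd-catalysed silylation of the C–I bond with hexamethyldisilane (Pd2(dba)3, dialkylbiarylphosphine, LiOAc, DMF, 100 °C) should give 2-oxo-8-(trimethylsilyl)-2H-chromen-7-yl acetate F6. Ammonolysis (NH3, MeOH, 0 °C) gives 7-hydroxy-8-(trimethylsilyl)-2H-chromen-2-one F7, and triflation (Tf2O, pyridine, CH2Cl2, 0 °C) gives 6.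

**Further compounds**

F1 | step 3 | (3R,4S,3′R,4′S)-enantiomer of 7 | C[Si](C)(C)c2c(ccc3c2OC(=O)[C@@H]2[C@H]3[C@@H]3C(=O)Oc4c([Si](C)(C)C)c(ccc4[C@@H]32)OS(=O)(=O)C(F)(F)F)OS(=O)(=O)C(F)(F)F
F2 | step 4 | 7-[(2-methylbut-3-yn-2-yl)oxy]-2H-chromen-2-one | C#CC(C)(C)Oc1ccc2ccc(=O)oc2c1
F3 | step 4 | seselin (8,8-dimethyl-2H,8H-pyrano[2,3-f]chromen-2-one) | CC1(C)C=Cc2c(O1)ccc1ccc(=O)oc21
F4 | step 4 | (3R,4S,3′R,4′S)-enantiomer of 16 | CC1(C)C=Cc2c(ccc3c2OC(=O)[C@@H]2[C@H]3[C@@H]3C(=O)Oc4c5c(ccc4[C@@H]32)OC(C)(C)C=C5)O1
F5 | step 2 | 8-iodo-2-oxo-2H-chromen-7-yl acetate | CC(=O)Oc1ccc2ccc(=O)oc2c1I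
F6 | step 2 | 2-oxo-8-(trimethylsilyl)-2H-chromen-7-yl acetate | CC(=O)Oc1ccc2ccc(=O)oc2c1[Si](C)(C)C
F7 | step 2 | 7-hydroxy-8-(trimethylsilyl)-2H-chromen-2-one | Oc1ccc2ccc(=O)oc2c1[Si](C)(C)C
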